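**Retrosynthetic overview**
- The target is the meso (2S,3R) 1,4-diketone. Its C1 and C4 carbonyl oxygens, each on a carbon bearing ring A (2,4-dihydroxyphenyl), stand 1,4 to each other across the C2–C3 bond that carries the two ring B (4-hydroxybenzyl) arms. This is the pattern left when O2 adds to the two ends of a 1,3-diene.
- 13 ⇐ hexabenzyl ether 12 ⇐ diol 11 ⇐ hydroxyl-directed syn hydrogenation of Z-enediol 10 ⇐ O–O reduction of cis-3,6-dihydro-1,2-dioxine 9. The ring locks the alkene as Z, and Z plus syn H2 gives meso.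
- 9 ⇐ [4+2] cycloaddition of singlet oxygen to the (1E,3E)-diene 7. The 1,2-dioxine is the only ring formed in the route and is opened again.
- 7 ⇐ oxidative homocoupling (C2–C3 bond) of (Z)-alkenylboronate 6 ⇐ syn borylcupration/protonation of alkyne 5 ⇐ alkyne 2 + benzylic chloride 3; 2 ⇐ aldehyde 1.
- A Heck arylation of 2,3-dibenzylbutadiene is not used, because β-hydride loss could go toward either benzylic CH2 and would scramble rings A and B.

Key step: step 5

Assumption: the target SMILES encodes the achiral meso (2S,3R) diastereomer, so only relative configuration has to be controlled; compounds 1 and 3 are taken as purchasable.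

**Step 1**
Reactants: 1 2,4-bis(benzyloxy)benzaldehyde
Product: 2 2,4-bis(benzyloxy)-1-ethynylbenzene
Conditions: dimethyl (1-diazo-2-oxopropyl)phosphonate, K2CO3, MeOH–THF, 0 °C to rt
Reagents that add atoms: dimethyl (1-diazo-2-oxopropyl)phosphonate, COP(=O)(OC)C(=[N+]=[N-])C(C)=O
Why: Seyferth–Gilbert homologation in the Ohira–Bestmann form: methanolysis releases the diazomethylphosphonate anion, which olefinates the aldehyde, and loss of N2 with 1,2-hydride shift gives the terminal alkyne; aryl benzyl ethers are inert to carbonate.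

**Step 2**
Reactants: 2 2,4-bis(benzyloxy)-1-ethynylbenzene; 3 4-(benzyloxy)benzyl chloride
Product: 5 2,4-bis(benzyloxy)-1-{3-[4-(benzyloxy)phenyl]prop-1-yn-1-yl}benzene, via alkynylmagnesium bromide 4 (not isolated)
Conditions: EtMgBr, THF, 0 to 50 °C; then CuBr (10 mol %), 3, THF, 65 °C
Reagents that add atoms: none
Why: Copper-catalysed coupling of an alkynyl Grignard reagent with a benzylic halide; the 4-alkoxybenzyl chloride is an activated electrophile, and the weakly basic alkynyl nucleophile should not isomerise the 1,3-diarylpropyne to the allene.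

**Step 3**
Reactants: 5 2,4-bis(benzyloxy)-1-{3-[4-(benzyloxy)phenyl]prop-1-yn-1-yl}benzene
Product: 6 2-{(Z)-1-[2,4-bis(benzyloxy)phenyl]-3-[4-(benzyloxy)phenyl]prop-1-en-2-yl}-4,4,5,5-tetramethyl-1,3,2-dioxaborolane
Conditions: B2pin2, CuCl (5 mol %), P(p-tol)3 (6 mol %), NaOt-Bu (5 mol %), MeOH (2 equiv), THF, rt
Reagents that add atoms: bis(pinacolato)diboron, CC1(C)OB(OC1(C)C)B1OC(C)(C)C(C)(C)O1
Why: Copper-catalysed formal hydroboration (syn borylcupration, then protonolysis of the C–Cu bond by MeOH): copper goes to the aryl-bearing carbon and boron to the benzyl-bearing carbon, and syn addition puts H and B cis, so ring A is trans to boron (Z); alkoxide is kept equimolar with copper so that no free base isomerises the propargylic CH2.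

**Step 4**
Reactants: 6 the (Z)-alkenylboronate (two molecules)
Product: 7 (1E,3E)-1,4-bis[2,4-bis(benzyloxy)phenyl]-2,3-bis[4-(benzyloxy)benzyl]buta-1,3-diene
Conditions: Pd(OAc)2 (5 mol %), K2CO3, O2 (1 atm), DMF–H2O, 50 °C
Reagents that add atoms: none
Why: Palladium-catalysed oxidative homocoupling of an alkenylboronate: two transmetalations to divalent palladium and reductive elimination form the C2–C3 bond with retention at both alkenes, so each ring A ends trans to the new bond (1E,3E), and O2 reoxidises zerovalent palladium.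

**Step 5**
Reactants: 7 the (1E,3E)-diene; 8 dioxygen (used as singlet oxygen)
Product: 9 cis-(3R,6S)-3,6-bis[2,4-bis(benzyloxy)phenyl]-4,5-bis[4-(benzyloxy)benzyl]-3,6-dihydro-1,2-dioxine (meso)
Conditions: O2, meso-tetraphenylporphyrin (1 mol %), visible light (> 400 nm), CH2Cl2, −20 °C
Reagents that add atoms: none
Why: Energy transfer from the excited porphyrin gives singlet oxygen, which adds as a two-atom dienophile to C1 and C4 of the s-cis conformer of 7 in a [4+2] cycloaddition, the known dye-sensitised photooxygenation of 1,4-diaryl-1,3-dienes to 3,6-dihydro-1,2-dioxines. The six-membered 1,2-dioxine ring closes by forming both C–O bonds on one face of the diene (suprafacial [4+2] mode), which leaves C4=C5 of the ring as a tetrasubstituted alkene whose two oxygen-bearing carbons are necessarily cis, that is Z. The new stereocentres C3 and C6 should come out cis because both E-configured termini carry ring A outward and are attacked from the same face; these centres are later removed, but their cis relation puts both hydroxyls of 10 on one face. The step needs [4+2] to beat the ene reaction at the allylic benzylic CH2 groups and [2+2] addition with cleavage at the electron-rich styrene bonds. The 2,3-dibenzyl substitution raises the s-cis population, the outward aryl groups leave the termini open, and a non-polar solvent at low temperature disfavours the polar paths to dioxetanes. Light above 400 nm is absorbed only by the sensitiser, so direct E/Z isomerisation of the diene is avoided.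

**Step 6**
Reactants: 9 the cis-dioxine
Product: 10 (1R,4S,2Z)-1,4-bis[2,4-bis(benzyloxy)phenyl]-2,3-bis[4-(benzyloxy)benzyl]but-2-ene-1,4-diol (meso)
Conditions: thiourea, MeOH–CH2Cl2, 0 °C to rt (crude 9 can be used directly)
Reagents that add atoms: none
Why: Thiourea reduction of a cyclic peroxide cleaves only the O–O bond, so the cis carbinol configuration and the ring-imposed Z geometry pass on unchanged; the neutral medium avoids Kornblum–DeLaMare rearrangement of the doubly benzylic peroxide.

**Step 7**
Reactants: 10 the Z-enediol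
Product: 11 (1R,2R,3S,4S)-1,4-bis[2,4-bis(benzyloxy)phenyl]-2,3-bis[4-(benzyloxy)benzyl]butane-1,4-diol (meso)
Conditions: H2 (10 bar), [Ir(cod)(PCy3)(py)]PF6 (10–20 mol %, in portions), CH2Cl2, rt
Reagents that add atoms: none
Why: Hydroxyl-directed homogeneous hydrogenation with the cationic iridium catalyst, which can reduce tetrasubstituted alkenes: in the conformer that minimises allylic 1,3-strain both hydroxyls lie on one alkene face and both ring A groups on the other, so iridium binds there and delivers both hydrogens syn to that face; syn addition to the Z alkene sets C2 and C3 in the meso relationship, and benzyl ethers are not cleaved by this catalyst.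

**Step 8**
Reactants: 11 the saturated meso diol
Product: 12 (2R,3S)-1,4-bis[2,4-bis(benzyloxy)phenyl]-2,3-bis[4-(benzyloxy)benzyl]butane-1,4-dione (meso)
Conditions: DMP (3 equiv), pyridine, CH2Cl2, 0 °C to rt
Reagents that add atoms: none
Why: Dess–Martin oxidation of both secondary benzylic alcohols under buffered, non-enolising conditions removes the two carbinol stereocentres and should leave the α-stereocentres C2 and C3 untouched.

**Step 9**
Reactants: 12 the hexabenzyl meso diketone
Product: 13 (2R,3S)-1,4-bis(2,4-dihydroxyphenyl)-2,3-bis(4-hydroxybenzyl)butane-1,4-dione (meso; CNP0406969.1)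
Conditions: H2 (1 atm), Pd/C (10 %), EtOAc–MeOH, rt
Reagents that add atoms: none
Why: Hydrogenolysis of the six aryl benzyl ethers under neutral conditions does not disturb the epimerisable C2 and C3 centres; the aryl ketones, deactivated by their ortho and para oxygen donors, should survive if the reaction is stopped when hydrogen uptake ends.

**Compound list**
1 | 2,4-bis(benzyloxy)benzaldehyde | O=Cc1ccc(OCc2ccccc2)cc1OCc1ccccc1 | starting material
2 | 2,4-bis(benzyloxy)-1-ethynylbenzene | C#Cc1ccc(OCc2ccccc2)cc1OCc1ccccc1 | intermediate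
3 | 4-(benzyloxy)benzyl chloride | ClCc1ccc(OCc2ccccc2)cc1 | starting material
4 | {[2,4-bis(benzyloxy)phenyl]ethynyl}magnesium bromide | Br[Mg]C#Cc1ccc(OCc2ccccc2)cc1OCc1ccccc1 | intermediate
5 | 2,4-bis(benzyloxy)-1-{3-[4-(benzyloxy)phenyl]prop-1-yn-1-yl}benzene | C(C#Cc1ccc(OCc2ccccc2)cc1OCc1ccccc1)c1ccc(OCc2ccccc2)cc1 | intermediate
6 | 2-{(Z)-1-[2,4-bis(benzyloxy)phenyl]-3-[4-(benzyloxy)phenyl]prop-1-en-2-yl}-4,4,5,5-tetramethyl-1,3,2-dioxaborolane | CC1(C)OB(OC1(C)C)/C(Cc1ccc(OCc2ccccc2)cc1)=C/c1ccc(OCc2ccccc2)cc1OCc1ccccc1 | intermediate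
7 | (1E,3E)-1,4-bis[2,4-bis(benzyloxy)phenyl]-2,3-bis[4-(benzyloxy)benzyl]buta-1,3-diene | O(Cc1ccccc1)c1ccc(/C=C(Cc2ccc(OCc3ccccc3)cc2)/C(Cc2ccc(OCc3ccccc3)cc2)=C/c2ccc(OCc3ccccc3)cc2OCc2ccccc2)c(OCc2ccccc2)c1 | intermediate
8 | dioxygen (used as singlet oxygen) | O=O | starting material
9 | cis-(3R,6S)-3,6-bis[2,4-bis(benzyloxy)phenyl]-4,5-bis[4-(benzyloxy)benzyl]-3,6-dihydro-1,2-dioxine (meso) | O1O[C@H](c2ccc(OCc3ccccc3)cc2OCc2ccccc2)C(Cc2ccc(OCc3ccccc3)cc2)=C(Cc2ccc(OCc3ccccc3)cc2)[C@@H]1c1ccc(OCc2ccccc2)cc1OCc1ccccc1 | intermediate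
10 | (1R,4S,2Z)-1,4-bis[2,4-bis(benzyloxy)phenyl]-2,3-bis[4-(benzyloxy)benzyl]but-2-ene-1,4-diol (meso) | O[C@H](c1ccc(OCc2ccccc2)cc1OCc1ccccc1)/C(Cc1ccc(OCc2ccccc2)cc1)=C(Cc1ccc(OCc2ccccc2)cc1)\[C@@H](O)c1ccc(OCc2ccccc2)cc1OCc1ccccc1 | intermediate
11 | (1R,2R,3S,4S)-1,4-bis[2,4-bis(benzyloxy)phenyl]-2,3-bis[4-(benzyloxy)benzyl]butane-1,4-diol (meso) | O[C@H](c1ccc(OCc2ccccc2)cc1OCc1ccccc1)[C@@H](Cc1ccc(OCc2ccccc2)cc1)[C@@H](Cc1ccc(OCc2ccccc2)cc1)[C@@H](O)c1ccc(OCc2ccccc2)cc1OCc1ccccc1 | intermediate
12 | (2R,3S)-1,4-bis[2,4-bis(benzyloxy)phenyl]-2,3-bis[4-(benzyloxy)benzyl]butane-1,4-dione (meso) | O=C(c1ccc(OCc2ccccc2)cc1OCc1ccccc1)[C@@H](Cc1ccc(OCc2ccccc2)cc1)[C@@H](Cc1ccc(OCc2ccccc2)cc1)C(=O)c1ccc(OCc2ccccc2)cc1OCc1ccccc1 | intermediate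
13 | (2R,3S)-1,4-bis(2,4-dihydroxyphenyl)-2,3-bis(4-hydroxybenzyl)butane-1,4-dione (meso) | O=C(c1ccc(O)cc1O)[C@@H](Cc1ccc(O)cc1)[C@@H](Cc1ccc(O)cc1)C(=O)c1ccc(O)cc1O | target

**Total step count:** 9
**Longest linear sequence:** 9 steps (1 → 13)

**Steps most likely to fail**

1. Step 5 (photooxygenation). The ene reaction at the allylic benzylic CH2 groups or dioxetane formation with cleavage of the electron-rich styrene bonds may outrun the [4+2] addition, and the doubly benzylic peroxide may rearrange during handling. The fallback sets out from alkyne 5 and comes back at diketone 12. Alkyne 5 would be hydrated with catalytic (Ph3P)AuNTf2 in aqueous dioxane at 60 °C, where the electron-rich ring A directs water to the aryl-bearing carbon, to give the aryl ketone 1-[2,4-bis(benzyloxy)phenyl]-3-[4-(benzyloxy)phenyl]propan-1-one F1. Its lithium enolate (LiN(i-Pr)2, THF, −78 °C) would be dimerised oxidatively with CuCl2 (DMF, −78 °C to rt), which forms the C2–C3 bond directly and should give 12 together with its racemic (2RS,3RS) diastereomer F2. Compound 12 would be separated by crystallisation or chromatography, and F2 could be equilibrated with a catalytic amine base and recycled. This gives up the stereochemical relay, so C2 and C3 are set without control.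

2. Step 7 (directed hydrogenation). The catalyst may deactivate before the hindered tetrasubstituted alkene turns over, or the acidic iridium hydride may ionise the electron-rich benzylic allylic hydroxyls and cause cyclodehydration to a dihydrofuran. The fallback sets out from Z-enediol 10 and comes back at 12. Both carbinols of 10 would be oxidised with DMP and pyridine (CH2Cl2, 0 °C, in the dark) to the Z-enedione (2Z)-1,4-bis[2,4-bis(benzyloxy)phenyl]-2,3-bis[4-(benzyloxy)benzyl]but-2-ene-1,4-dione F3. Its electron-poor alkene would then be hydrogenated heterogeneously (H2, Pd/C, EtOAc containing pyridine to spare the benzyl ethers, rt). Syn addition to the Z alkene again leads to meso diketone 12.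

3. Step 4 (oxidative homocoupling). Protodeboronation or oxidation of the C–B bond may outpace the second transmetalation at the hindered α-branched alkenylboronate. The fallback sets out from boronate 6 and comes back at diene 7. Half of 6 would be converted with retention into the alkenyl iodide (E)-2,4-bis(benzyloxy)-1-{3-[4-(benzyloxy)phenyl]-2-iodoprop-1-en-1-yl}benzene F4 (aqueous NaOH, then I2, THF, 0 °C). F4 would then be joined to the other half of 6 by Suzuki–Miyaura cross-coupling (Pd(PPh3)4, aqueous K3PO4, THF, 60 °C). Both partners keep their geometry, so the (1E,3E)-diene 7 results.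

**Further compounds**
F1 | step 5 | 1-[2,4-bis(benzyloxy)phenyl]-3-[4-(benzyloxy)phenyl]propan-1-one | O=C(CCc1ccc(OCc2ccccc2)cc1)c1ccc(OCc2ccccc2)cc1OCc1ccccc1
F2 | step 5 | (2RS,3RS)-1,4-bis[2,4-bis(benzyloxy)phenyl]-2,3-bis[4-(benzyloxy)benzyl]butane-1,4-dione (racemic diastereomer, 2S,3S enantiomer drawn) | O=C(c1ccc(OCc2ccccc2)cc1OCc1ccccc1)[C@@H](Cc1ccc(OCc2ccccc2)cc1)[C@H](Cc1ccc(OCc2ccccc2)cc1)C(=O)c1ccc(OCc2ccccc2)cc1OCc1ccccc1
F3 | step 7 | (2Z)-1,4-bis[2,4-bis(benzyloxy)phenyl]-2,3-bis[4-(benzyloxy)benzyl]but-2-ene-1,4-dione | O=C(c1ccc(OCc2ccccc2)cc1OCc1ccccc1)/C(Cc1ccc(OCc2ccccc2)cc1)=C(Cc1ccc(OCc2ccccc2)cc1)\C(=O)c1ccc(OCc2ccccc2)cc1OCc1ccccc1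
F4 | step 4 | (E)-2,4-bis(benzyloxy)-1-{3-[4-(benzyloxy)phenyl]-2-iodoprop-1-en-1-yl}benzene | I/C(Cc1ccc(OCc2ccccc2)cc1)=C/c1ccc(OCc2ccccc2)cc1OCc1ccccc1
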